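**Plan**

1. Numbering (daucane): C1 methyl-bearing fusion carbon, C2/C3 ring CH2, C4 isopropyl carbinol, C5 fusion CH, C6 ester carbon, C7 ketone, C8 methyl carbinol, C9 CHOH, C10 CH2; ring A is the five-membered ring (C1–C5), ring B the seven-membered ring (C1, C5–C10).
2. Enabling feature: in ring A the oxygenated C4 lies β to quaternary C1 and next to C5, which carries C6. C1, C5 and C6 (three contiguous stereocentres) therefore map onto the β-carbon, the α-carbon and the aldol carbinol of a cyclopent-2-enone whose carbonyl is C4.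
3. Retrosynthetic cuts, in order: the O6–acyl bond; the C7 and C8 oxygens (back to a C7=C8 alkene); C7=C8 of ring B (metathesis); C8–C9 (isopropenyl onto an aldehyde); C4–isopropyl; C1–CH3 together with C5–C6 (conjugate methylation/aldol); C1–C10 (side arm onto the cyclopentenone).
4. Forward: ring A is bought as 3-ethoxycyclopentenone. The C10–C9 acetal arm is attached, methyl and acrolein are added in one operation, isopropyl is added to C4 and C8 to C9, and ring B is closed by metathesis. C9, C8 and C7 are then adjusted and the 4-hydroxybenzoate is placed on O6.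
5. Stereochemistry: C1 from the chiral copper catalyst; C5 and C6 from the aldol (aldehyde anti to the larger C1 arm, anti aldol from the ring (E)-enolate); C4 from isopropyl attack anti to the C5 side chain; C9 from CBS reduction; C8 from osmylation directed by the C9 hydroxyl.

Key step: step 2

Assumption: L* is a binaphthol-derived N,N-bis(1-phenylethyl)phosphoramidite, used as the antipode that delivers methyl to the Si face of the β-carbon of 4 (giving the 3R adduct); its sense of induction is assumed to follow that of simple 3-alkylcyclopentenones.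

**Route**

Step 1
Reactants: 1 3-ethoxycyclopent-2-en-1-one; 2 (1,3-dioxolan-2-ylmethyl)magnesium bromide
Product: 4 3-(1,3-dioxolan-2-ylmethyl)cyclopent-2-en-1-one, via tertiary allylic alcohol 3 (not isolated)
Conditions: 2 (1.3 equiv), THF, 0 °C to rt; then 1 M aq. HCl, 0 °C, 15 min
Reagents that add atoms: (1,3-dioxolan-2-ylmethyl)magnesium bromide 2, Br[Mg]CC1OCCO1; water, O
Why: Stork–Danheiser transposition, in which 1,2-addition of the Grignard reagent to the vinylogous ester and acid-induced loss of ethanol with allylic shift should give the 3-substituted enone, the brief cold acid treatment being too mild to open the dioxolane.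

Step 2
Reactants: 4 3-(1,3-dioxolan-2-ylmethyl)cyclopent-2-en-1-one; 5 trimethylaluminium; 6 acrolein
Product: 8 (2S,3R)-3-(1,3-dioxolan-2-ylmethyl)-2-[(1S)-1-hydroxyprop-2-en-1-yl]-3-methylcyclopentan-1-one, via dimethylaluminium enolate 7 (not isolated)
Conditions: Cu(OTf)2 (5 mol %), phosphoramidite L* (10 mol %), Me3Al (1.3 equiv), Et2O, −30 °C; then acrolein (3 equiv), THF, −78 to −40 °C
Reagents that add atoms: trimethylaluminium 5, C[Al](C)C; acrolein 6, C=CC=O
Why: A methylcopper species generated from Me3Al and the phosphoramidite-ligated copper salt adds 1,4 to enone 4, and the regiodefined dimethylaluminium enolate 7 then adds 1,2 to acrolein through a closed six-membered transition state. The closest known reaction type is the copper-catalysed asymmetric conjugate addition of trialkylaluminium reagents to 3-substituted cyclic enones with aldol trapping of the aluminium enolate. No ring is closed; the step forms the C1–CH3 and C5–C6 bonds. C1 is set by the chiral ligand on copper, C5 by approach of the aldehyde to the enolate face anti to the larger dioxolanylmethyl arm on C1, and C6 by the chair-like Zimmerman–Traxler arrangement of the ring-locked (E)-enolate, which should favour the anti aldol required for C6. The step needs 1,4- rather than 1,2-transfer of methyl and carbonyl rather than conjugate attack on acrolein, which the copper catalyst and the oxygen-bound aluminium enolate secure, while ether solvent and low temperature should keep Me3Al from opening the acetal.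

Step 3
Reactants: 8 (2S,3R)-3-(1,3-dioxolan-2-ylmethyl)-2-[(1S)-1-hydroxyprop-2-en-1-yl]-3-methylcyclopentan-1-one
Product: 9 (2S,3R)-2-[(1S)-1-(tert-butyldimethylsilyloxy)prop-2-en-1-yl]-3-(1,3-dioxolan-2-ylmethyl)-3-methylcyclopentan-1-one
Conditions: TBSOTf, 2,6-lutidine, CH2Cl2, −78 °C
Reagents that add atoms: tert-butyldimethylsilyl triflate, CC(C)(C)[Si](C)(C)OS(=O)(=O)C(F)(F)F
Why: Silylation of the secondary aldol hydroxyl with a silyl triflate and a hindered base at low temperature should outrun retro-aldol cleavage and dehydration and leave the ketone and the acetal untouched.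

Step 4
Reactants: 9 (2S,3R)-2-[(1S)-1-(tert-butyldimethylsilyloxy)prop-2-en-1-yl]-3-(1,3-dioxolan-2-ylmethyl)-3-methylcyclopentan-1-one; 10 isopropylmagnesium chloride
Product: 11 (1R,2S,3R)-2-[(1S)-1-(tert-butyldimethylsilyloxy)prop-2-en-1-yl]-3-(1,3-dioxolan-2-ylmethyl)-3-methyl-1-(propan-2-yl)cyclopentan-1-ol
Conditions: anhydrous CeCl3, iPrMgCl (3 equiv each), THF, −78 to 0 °C
Reagents that add atoms: isopropylmagnesium chloride 10, CC(C)[Mg]Cl
Why: Organocerium addition, in which the weakly basic isopropylcerium reagent should add to the hindered enolisable ketone without enolisation, reduction or β-elimination of the silyloxy group, entering anti to the adjacent C5 side chain and the C1 methyl so that the C4 hydroxyl ends cis to both.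

Step 5
Reactants: 11 (1R,2S,3R)-2-[(1S)-1-(tert-butyldimethylsilyloxy)prop-2-en-1-yl]-3-(1,3-dioxolan-2-ylmethyl)-3-methyl-1-(propan-2-yl)cyclopentan-1-ol
Product: 12 2-{(1R,2S,3R)-2-[(1S)-1-(tert-butyldimethylsilyloxy)prop-2-en-1-yl]-3-hydroxy-1-methyl-3-(propan-2-yl)cyclopentyl}acetaldehyde
Conditions: PPTS, acetone/H2O (10:1), reflux
Reagents that add atoms: water, O
Why: Acid-catalysed acetal hydrolysis should free the C9 aldehyde under conditions that a secondary TBS ether and a tertiary alcohol tolerate, and the C4 hydroxyl cannot form a lactol because it is trans to the aldehyde arm on the ring.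

Step 6
Reactants: 12 2-{(1R,2S,3R)-2-[(1S)-1-(tert-butyldimethylsilyloxy)prop-2-en-1-yl]-3-hydroxy-1-methyl-3-(propan-2-yl)cyclopentyl}acetaldehyde; 13 isopropenylmagnesium bromide
Product: 14 (1R,2S,3R)-2-[(1S)-1-(tert-butyldimethylsilyloxy)prop-2-en-1-yl]-3-(2-hydroxy-3-methylbut-3-en-1-yl)-3-methyl-1-(propan-2-yl)cyclopentan-1-ol (both C9 epimers)
Conditions: isopropenylMgBr (2.5 equiv), THF, −78 to 0 °C
Reagents that add atoms: isopropenylmagnesium bromide 13, CC(=C)[Mg]Br
Why: Grignard 1,2-addition to the aldehyde forms the C8–C9 bond (the first equivalent is consumed by the tertiary hydroxyl); no useful control at C9 is expected, and both epimers are carried on because C9 is reset in steps 8 and 9.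

Step 7
Reactants: 14 (1R,2S,3R)-2-[(1S)-1-(tert-butyldimethylsilyloxy)prop-2-en-1-yl]-3-(2-hydroxy-3-methylbut-3-en-1-yl)-3-methyl-1-(propan-2-yl)cyclopentan-1-ol (both C9 epimers)
Product: 15 (1R,4R,5S,6S)-6-(tert-butyldimethylsilyloxy)dauc-7-ene-4,9-diol (both C9 epimers)
Conditions: second-generation Grubbs catalyst (H2IMes)(PCy3)Cl2Ru=CHPh (5–10 mol %), CH2Cl2 (5 mM), 40 °C
Reagents that add atoms: none
Why: Ring-closing metathesis between the vinyl and isopropenyl groups, initiated at the monosubstituted alkene, should close the trans-fused ring B as its trisubstituted C7=C8 alkene with loss of ethylene.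

Step 8
Reactants: 15 (1R,4R,5S,6S)-6-(tert-butyldimethylsilyloxy)dauc-7-ene-4,9-diol (both C9 epimers)
Product: 16 (1R,4R,5S,6S)-6-(tert-butyldimethylsilyloxy)-4-hydroxydauc-7-en-9-one
Conditions: Dess–Martin periodinane, CH2Cl2, rt
Reagents that add atoms: none
Why: Dess–Martin oxidation of the secondary allylic alcohol should converge both C9 epimers on one enone while the tertiary C4 hydroxyl and the silyl ether stay inert.

Step 9
Reactants: 16 (1R,4R,5S,6S)-6-(tert-butyldimethylsilyloxy)-4-hydroxydauc-7-en-9-one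
Product: 17 (1R,4R,5S,6S,9S)-6-(tert-butyldimethylsilyloxy)dauc-7-ene-4,9-diol
Conditions: (R)-2-methyl-CBS-oxazaborolidine (0.5 equiv), catecholborane (3 equiv), toluene, −78 °C
Reagents that add atoms: none
Why: Corey–Bakshi–Shibata reduction, in which the α-methylalkenyl carbon C8 acts as the large and the C10 methylene as the small ketone substituent, so that the (R)-oxazaborolidine should deliver hydride 1,2 under catalyst control to give the 9S alcohol with its hydroxyl on the α face (cis to H5, trans to the C1 methyl).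

Step 10
Reactants: 17 (1R,4R,5S,6S,9S)-6-(tert-butyldimethylsilyloxy)dauc-7-ene-4,9-diol
Product: 19 (1R,4R,5S,6R,7R,8S,9S)-6-(tert-butyldimethylsilyloxy)daucane-4,7,8,9-tetrol, via cyclic osmate ester 18 (not isolated)
Conditions: OsO4 (1.05 equiv), TMEDA (1.1 equiv), CH2Cl2, −78 °C; then ethylenediamine, rt
Reagents that add atoms: osmium tetroxide, O=[Os](=O)(=O)=O
Why: Hydroxyl-directed dihydroxylation, in which the OsO4·TMEDA complex accepts a hydrogen bond from the allylic C9 hydroxyl and should therefore add syn to it on the α face, setting the C8 tertiary carbinol (and the temporary C7 carbinol) cis to O9 against the usual anti preference of osmylation.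

Step 11
Reactants: 19 (1R,4R,5S,6R,7R,8S,9S)-6-(tert-butyldimethylsilyloxy)daucane-4,7,8,9-tetrol
Product: 20 (1R,4R,5S,6R,7R,8R,9S)-6-(tert-butyldimethylsilyloxy)-8,9-(isopropylidenedioxy)daucane-4,7-diol
Conditions: 2,2-dimethoxypropane, PPTS (cat.), CH2Cl2, rt
Reagents that add atoms: 2,2-dimethoxypropane, COC(C)(C)OC
Why: Acid-catalysed, equilibrating acetonide formation should select the 8,9-diol, because the C9 hydroxyl is the most accessible one and a 7,8-acetal would be pressed against the cis silyloxy group on C6, which leaves the C7 hydroxyl as the only free secondary alcohol.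

Step 12
Reactants: 20 (1R,4R,5S,6R,7R,8R,9S)-6-(tert-butyldimethylsilyloxy)-8,9-(isopropylidenedioxy)daucane-4,7-diol
Product: 21 (1R,4R,5S,6R,8S,9S)-6-(tert-butyldimethylsilyloxy)-4-hydroxy-8,9-(isopropylidenedioxy)daucan-7-one
Conditions: Dess–Martin periodinane, CH2Cl2, rt
Reagents that add atoms: none
Why: Dess–Martin oxidation of the remaining secondary alcohol should give the C7 ketone under non-basic conditions that do not epimerise C6 or disturb the acetonide, the silyl ether or the tertiary hydroxyl.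

Step 13
Reactants: 21 (1R,4R,5S,6R,8S,9S)-6-(tert-butyldimethylsilyloxy)-4-hydroxy-8,9-(isopropylidenedioxy)daucan-7-one
Product: 22 (1R,4R,5S,6R,8S,9S)-4,6-dihydroxy-8,9-(isopropylidenedioxy)daucan-7-one
Conditions: HF·pyridine, THF/pyridine, 0 °C to rt
Reagents that add atoms: none
Why: Fluoride-mediated silyl ether cleavage in a buffered, non-basic medium should free O6 without epimerisation at C6 or α-ketol isomerisation and leave the acetonide in place.

Step 14
Reactants: 22 (1R,4R,5S,6R,8S,9S)-4,6-dihydroxy-8,9-(isopropylidenedioxy)daucan-7-one; 23 4-(benzyloxy)benzoyl chloride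
Product: 24 (1R,4R,5S,6R,8S,9S)-4-hydroxy-8,9-(isopropylidenedioxy)-7-oxodaucan-6-yl 4-(benzyloxy)benzoate
Conditions: 23 (1.5 equiv), pyridine, DMAP (cat.), CH2Cl2, 0 °C
Reagents that add atoms: 4-(benzyloxy)benzoyl chloride 23, O=C(Cl)c1ccc(OCc2ccccc2)cc1
Why: DMAP-catalysed acylation should take place at the only secondary hydroxyl, the tertiary C4 hydroxyl being too hindered to react, with retention at C6 because its C–O bond is not touched.

Step 15
Reactants: 24 (1R,4R,5S,6R,8S,9S)-4-hydroxy-8,9-(isopropylidenedioxy)-7-oxodaucan-6-yl 4-(benzyloxy)benzoate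
Product: 25 (1R,4R,5S,6R,8S,9S)-4,8,9-trihydroxy-7-oxodaucan-6-yl 4-(benzyloxy)benzoate
Conditions: 2 M aq. HCl/THF (1:2), rt
Reagents that add atoms: none
Why: Acid hydrolysis of the isopropylidene acetal should release the 8,9-diol under conditions that leave the aryl ester, the benzyl ether, the ketone and the tertiary alcohols intact.

Step 16
Reactants: 25 (1R,4R,5S,6R,8S,9S)-4,8,9-trihydroxy-7-oxodaucan-6-yl 4-(benzyloxy)benzoate
Product: 26 (1R,4R,5S,6R,8S,9S)-4,8,9-trihydroxy-7-oxodaucan-6-yl 4-hydroxybenzoate (CNP0241001.1)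
Conditions: H2 (1 atm), 10% Pd/C, EtOAc, rt
Reagents that add atoms: none
Why: Catalytic hydrogenolysis should cleave only the benzylic C–O bond of the aryl benzyl ether, freeing the phenol without reducing the aliphatic ketone or the ester.

**Compound list**

1 | 3-ethoxycyclopent-2-en-1-one | CCOC1=CC(=O)CC1 | starting material
2 | (1,3-dioxolan-2-ylmethyl)magnesium bromide | Br[Mg]CC1OCCO1 | starting material
3 | 1-(1,3-dioxolan-2-ylmethyl)-3-ethoxycyclopent-2-en-1-ol (racemic; centre lost on transposition) | CCOC1=CC(O)(CC2OCCO2)CC1 | intermediate (not isolated)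
4 | 3-(1,3-dioxolan-2-ylmethyl)cyclopent-2-en-1-one | O=C1C=C(CC2OCCO2)CC1 | intermediate
5 | trimethylaluminium | C[Al](C)C | starting material
6 | acrolein | C=CC=O | starting material
7 | dimethyl{[(3R)-3-(1,3-dioxolan-2-ylmethyl)-3-methylcyclopent-1-en-1-yl]oxy}alumane | C[Al](C)OC1=C[C@@](C)(CC2OCCO2)CC1 | intermediate (not isolated)
8 | (2S,3R)-3-(1,3-dioxolan-2-ylmethyl)-2-[(1S)-1-hydroxyprop-2-en-1-yl]-3-methylcyclopentan-1-one | O=C1CC[C@](C)(CC2OCCO2)[C@H]1[C@@H](O)C=C | intermediate
9 | (2S,3R)-2-[(1S)-1-(tert-butyldimethylsilyloxy)prop-2-en-1-yl]-3-(1,3-dioxolan-2-ylmethyl)-3-methylcyclopentan-1-one | O=C1CC[C@](C)(CC2OCCO2)[C@H]1[C@@H](O[Si](C)(C)C(C)(C)C)C=C | intermediate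
10 | isopropylmagnesium chloride | CC(C)[Mg]Cl | starting material
11 | (1R,2S,3R)-2-[(1S)-1-(tert-butyldimethylsilyloxy)prop-2-en-1-yl]-3-(1,3-dioxolan-2-ylmethyl)-3-methyl-1-(propan-2-yl)cyclopentan-1-ol | CC(C)[C@]1(O)CC[C@](C)(CC2OCCO2)[C@H]1[C@@H](O[Si](C)(C)C(C)(C)C)C=C | intermediate
12 | 2-{(1R,2S,3R)-2-[(1S)-1-(tert-butyldimethylsilyloxy)prop-2-en-1-yl]-3-hydroxy-1-methyl-3-(propan-2-yl)cyclopentyl}acetaldehyde | CC(C)[C@]1(O)CC[C@](C)(CC=O)[C@H]1[C@@H](O[Si](C)(C)C(C)(C)C)C=C | intermediate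
13 | isopropenylmagnesium bromide | CC(=C)[Mg]Br | starting material
14 | (1R,2S,3R)-2-[(1S)-1-(tert-butyldimethylsilyloxy)prop-2-en-1-yl]-3-(2-hydroxy-3-methylbut-3-en-1-yl)-3-methyl-1-(propan-2-yl)cyclopentan-1-ol, both C9 epimers | CC(C)[C@]1(O)CC[C@](C)(CC(O)C(C)=C)[C@H]1[C@@H](O[Si](C)(C)C(C)(C)C)C=C | intermediate
15 | (1R,4R,5S,6S)-6-(tert-butyldimethylsilyloxy)dauc-7-ene-4,9-diol, both C9 epimers | CC(C)[C@]1(O)CC[C@]2(C)CC(O)C(C)=C[C@H](O[Si](C)(C)C(C)(C)C)[C@H]21 | intermediate
16 | (1R,4R,5S,6S)-6-(tert-butyldimethylsilyloxy)-4-hydroxydauc-7-en-9-one | CC(C)[C@]1(O)CC[C@]2(C)CC(=O)C(C)=C[C@H](O[Si](C)(C)C(C)(C)C)[C@H]21 | intermediate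
17 | (1R,4R,5S,6S,9S)-6-(tert-butyldimethylsilyloxy)dauc-7-ene-4,9-diol | CC(C)[C@]1(O)CC[C@]2(C)C[C@H](O)C(C)=C[C@H](O[Si](C)(C)C(C)(C)C)[C@H]21 | intermediate
18 | 7α,8α-cyclic osmate ester of 19 (dioxo-osmium glycolate chelated by TMEDA) | CC(C)[C@]1(O)CC[C@]2(C)C[C@H](O)[C@]3(C)O[Os-2]4(=O)(=O)([N+](C)(C)CC[N+]4(C)C)O[C@@H]3[C@H](O[Si](C)(C)C(C)(C)C)[C@H]21 | intermediate (not isolated)
19 | (1R,4R,5S,6R,7R,8S,9S)-6-(tert-butyldimethylsilyloxy)daucane-4,7,8,9-tetrol | CC(C)[C@]1(O)CC[C@]2(C)C[C@H](O)[C@](C)(O)[C@H](O)[C@H](O[Si](C)(C)C(C)(C)C)[C@H]21 | intermediate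
20 | (1R,4R,5S,6R,7R,8R,9S)-6-(tert-butyldimethylsilyloxy)-8,9-(isopropylidenedioxy)daucane-4,7-diol | CC(C)[C@]1(O)CC[C@]2(C)C[C@@H]3OC(C)(C)O[C@]3(C)[C@H](O)[C@H](O[Si](C)(C)C(C)(C)C)[C@H]21 | intermediate
21 | (1R,4R,5S,6R,8S,9S)-6-(tert-butyldimethylsilyloxy)-4-hydroxy-8,9-(isopropylidenedioxy)daucan-7-one | CC(C)[C@]1(O)CC[C@]2(C)C[C@@H]3OC(C)(C)O[C@]3(C)C(=O)[C@H](O[Si](C)(C)C(C)(C)C)[C@H]21 | intermediate
22 | (1R,4R,5S,6R,8S,9S)-4,6-dihydroxy-8,9-(isopropylidenedioxy)daucan-7-one | CC(C)[C@]1(O)CC[C@]2(C)C[C@@H]3OC(C)(C)O[C@]3(C)C(=O)[C@H](O)[C@H]21 | intermediate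
23 | 4-(benzyloxy)benzoyl chloride | O=C(Cl)c1ccc(OCc2ccccc2)cc1 | starting material
24 | (1R,4R,5S,6R,8S,9S)-4-hydroxy-8,9-(isopropylidenedioxy)-7-oxodaucan-6-yl 4-(benzyloxy)benzoate | CC(C)[C@]1(O)CC[C@]2(C)C[C@@H]3OC(C)(C)O[C@]3(C)C(=O)[C@H](OC(=O)c4ccc(OCc5ccccc5)cc4)[C@H]21 | intermediate
25 | (1R,4R,5S,6R,8S,9S)-4,8,9-trihydroxy-7-oxodaucan-6-yl 4-(benzyloxy)benzoate | CC(C)[C@]1(O)CC[C@]2(C)C[C@H](O)[C@](C)(O)C(=O)[C@H](OC(=O)c3ccc(OCc4ccccc4)cc3)[C@H]21 | intermediate
26 | (1R,4R,5S,6R,8S,9S)-4,8,9-trihydroxy-7-oxodaucan-6-yl 4-hydroxybenzoate (CNP0241001.1) | CC(C)[C@]1(O)CC[C@]2(C)C[C@H](O)[C@](C)(O)C(=O)[C@H](OC(=O)c3ccc(O)cc3)[C@H]21 | target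

**Step count and risks**

Total: 16 steps. Longest linear sequence: 16 steps (1 to 26); all other inputs are commercial.

Steps most likely to fail:

Step 2. The aluminium enolate sits next to the new quaternary carbon, so C–C bond formation with acrolein may be sluggish, methyl transfer from aluminium to the aldehyde may compete, or facial and anti/syn selectivity in the aldol may be poor. The fallback sets out from 4 and comes back at 8. The conjugate addition is run alone and enolate 7 is silylated with Et3SiOTf to give triethyl{[(3R)-3-(1,3-dioxolan-2-ylmethyl)-3-methylcyclopent-1-en-1-yl]oxy}silane F1, which is isolated and allows the enantiomeric purity to be checked. F1 is cleaved with MeLi in THF at 0 °C to lithium (3R)-3-(1,3-dioxolan-2-ylmethyl)-3-methylcyclopent-1-en-1-olate F2, which should add to acrolein at −78 °C through a lithium Zimmerman–Traxler transition state to give 8.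

Step 10. The bulky silyloxy group on C6 crowds the α face to which the C9 hydroxyl directs the osmium reagent, so osmylation may be slow or may lose facial selectivity. The fallback sets out from 17 and comes back at 21; it builds the cis-8,9-diol by inversion instead of delivery.
- O9 is converted with Boc2O/DMAP into the 9-O-tert-butoxycarbonyl derivative of 17 F3.
- mCPBA, which should attack anti to both allylic oxygens, gives the 7β,8β-epoxide of F3 F4.
- BF3·OEt2 at −40 °C should trigger opening at the tertiary C8 by the carbonate carbonyl with inversion, giving the 8α,9α-cyclic carbonate of 6-O-TBS-daucane-4,7β,8α,9α-tetrol F5.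
- K2CO3/MeOH gives the C7 epimer of 19 F6.
- 2,2-Dimethoxypropane/PPTS gives the C7 epimer of 20 F7, the 8,9-diol now being the only cis pair.
- Dess–Martin oxidation of F7 gives 21.

Step 11. Ketal formation may show poor regioselectivity (7,8- against 8,9-acetonide) or give mixtures that equilibrate slowly. The fallback sets out from 19 and comes back at 21; it uses kinetic steric differentiation by monosilylation.
- Et3SiOTf/2,6-lutidine at −78 °C should silylate the least hindered secondary hydroxyl to give the 9-O-triethylsilyl ether of 19 F8.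
- Dess–Martin oxidation gives the 9-O-triethylsilyl ether of (1R,4R,5S,6R,8S,9S)-6-(tert-butyldimethylsilyloxy)-4,8,9-trihydroxydaucan-7-one F9.
- PPTS/MeOH removes only the triethylsilyl group to give (1R,4R,5S,6R,8S,9S)-6-(tert-butyldimethylsilyloxy)-4,8,9-trihydroxydaucan-7-one F10.
- The single cis-diol of F10 is ketalised with 2,2-dimethoxypropane/PPTS to give 21.

Further compounds
F1 | step 2 | triethyl{[(3R)-3-(1,3-dioxolan-2-ylmethyl)-3-methylcyclopent-1-en-1-yl]oxy}silane | CC[Si](CC)(CC)OC1=C[C@@](C)(CC2OCCO2)CC1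
F2 | step 2 | lithium (3R)-3-(1,3-dioxolan-2-ylmethyl)-3-methylcyclopent-1-en-1-olate | [Li]OC1=C[C@@](C)(CC2OCCO2)CC1
F3 | step 10 | 9-O-tert-butoxycarbonyl derivative of 17 | CC(C)[C@]1(O)CC[C@]2(C)C[C@H](OC(=O)OC(C)(C)C)C(C)=C[C@H](O[Si](C)(C)C(C)(C)C)[C@H]21
F4 | step 10 | 7β,8β-epoxide of F3 | CC(C)[C@]1(O)CC[C@]2(C)C[C@H](OC(=O)OC(C)(C)C)[C@@]3(C)O[C@H]3[C@H](O[Si](C)(C)C(C)(C)C)[C@H]21
F5 | step 10 | 8α,9α-cyclic carbonate of 6-O-TBS-daucane-4,7β,8α,9α-tetrol | CC(C)[C@]1(O)CC[C@]2(C)C[C@@H]3OC(=O)O[C@]3(C)[C@@H](O)[C@H](O[Si](C)(C)C(C)(C)C)[C@H]21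
F6 | step 10 | C7 epimer of 19 (7β-hydroxyl) | CC(C)[C@]1(O)CC[C@]2(C)C[C@H](O)[C@](C)(O)[C@@H](O)[C@H](O[Si](C)(C)C(C)(C)C)[C@H]21
F7 | step 10 | C7 epimer of 20 (7β-hydroxyl) | CC(C)[C@]1(O)CC[C@]2(C)C[C@@H]3OC(C)(C)O[C@]3(C)[C@@H](O)[C@H](O[Si](C)(C)C(C)(C)C)[C@H]21
F8 | step 11 | 9-O-triethylsilyl ether of 19 | CC(C)[C@]1(O)CC[C@]2(C)C[C@H](O[Si](CC)(CC)CC)[C@](C)(O)[C@H](O)[C@H](O[Si](C)(C)C(C)(C)C)[C@H]21
F9 | step 11 | 9-O-triethylsilyl ether of (1R,4R,5S,6R,8S,9S)-6-(tert-butyldimethylsilyloxy)-4,8,9-trihydroxydaucan-7-one | CC(C)[C@]1(O)CC[C@]2(C)C[C@H](O[Si](CC)(CC)CC)[C@](C)(O)C(=O)[C@H](O[Si](C)(C)C(C)(C)C)[C@H]21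
F10 | step 11 | (1R,4R,5S,6R,8S,9S)-6-(tert-butyldimethylsilyloxy)-4,8,9-trihydroxydaucan-7-one | CC(C)[C@]1(O)CC[C@]2(C)C[C@H](O)[C@](C)(O)C(=O)[C@H](O[Si](C)(C)C(C)(C)C)[C@H]21
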